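## Retrosynthetic overview

- Numbering (lindenane, per half): cyclopropane C1–C2–C3; five-membered ring C1/C3/C4/C5/C10; ring B C5–C10; CH3-14 on C10; CH2-15 on C4; C11 (ester carbon C12) on C7; β is the face of CH3-14. The strategy rests on the two C11 carbons of the 12-membered ring C11–C7=C6–C5=C4–C15–C11′–C7′=C6′–C5′=C4′–C15′: each is an ester α-carbon bonded to the dienyl carbon C7 and to CH2-15′, so without its methyl it is an enolisable CH whose configuration does not matter.
- Target 38 ⇐ C8 oxidation and desilylation ⇐ 35 ⇐ (key) double enolate C-methylation at C11 and C11′ of macrocycle 33.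
- 33 ⇐ two C11–C15′ enolate alkylations made one after the other: ester 26 plus bromide triflate 28, then the second acetate arm and a ring-closing alkylation; both partners come from dienyl triflate 24, both acetate arms from one stock solution of zinc reagent 25 (Pd(PPh3)4-catalysed coupling).
- 24 ⇐ tricyclic triketone 14 (C15 by Stille coupling at C4, 9β-OH by carbonyl reduction, C8–OH by enol ether oxidation); ring B of 14 ⇐ Claisen cyclisation (C7–C8) after vinyl conjugate addition at C10 and C5 alkylation with methyl bromoacetate.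
- Ring order: cyclopropane and five-membered ring together (Hodgson cyclopropanation from (S)-epichlorohydrin, enone 7), then ring B, then the 12-membered ring; the two C11 methyls come last.

Key step: step 25

Remark: C8 ends as the ketone and is a spectator centre; it is carried as the 8α-triethylsilyl ether (C9 as the tert-butyldimethylsilyl ether), which needs no acid for removal and puts the silyloxy group on the face away from the incoming methyl.

Remark: a half carrying both the enolisable arm and the allylic bromide would lose bromide by 1,8-elimination on deprotonation, so the first electrophile carries a triflate in place of the arm. C5 in 12–14 and C11 in 29–33 are drawn without configuration (epimer mixtures that converge).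

## Route

Step 1
Reactants: 1 (S)-epichlorohydrin; 2 crotylmagnesium chloride
Product: 4 (2S)-2-(2-methylbut-3-en-1-yl)oxirane, via chlorohydrin 3 (not isolated)
Conditions: 2 (1.2 equiv), THF, −40 to 0 °C; then NaOH (aq), 20 °C
Reagents that add atoms: crotylmagnesium chloride 2, CC=CC[Mg]Cl
Why: Allylic Grignard opening of the epoxide at its CH2 terminus through the γ-carbon of the crotyl reagent (SE2′), then base-induced closure of the chlorohydrin (Williamson-type epoxide formation), carries the stereocentre of 1 over unchanged; the methyl-bearing carbon forms as both epimers, which is harmless because it becomes sp2 in step 3.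

Step 2
Reactants: 4 (2S)-2-(2-methylbut-3-en-1-yl)oxirane
Product: 5 4-methylbicyclo[3.1.0]hexan-2-ol (OH trans to the cyclopropane CH2)
Conditions: LiTMP (from 2,2,6,6-tetramethylpiperidine and n-BuLi, 2 equiv), t-BuOMe, 0 to 20 °C
Reagents that add atoms: none
Why: Hodgson cyclopropanation: the epoxide CH2 is lithiated trans to the chain and the carbenoid adds to the pendant alkene through a chair-like transition state, so the epoxide stereocentre should fix both ring-fusion carbons (later C1 and C3) and give the alcohol trans to the cyclopropane.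

Step 3
Reactants: 5 4-methylbicyclo[3.1.0]hexan-2-ol
Product: 7 (1S,5R)-4-methylbicyclo[3.1.0]hex-3-en-2-one, via ketone 6 (not isolated)
Conditions: IBX (3 equiv), DMSO, 25 then 70 °C
Reagents that add atoms: none
Why: IBX oxidation of the secondary alcohol followed by IBX dehydrogenation of the ketone through its only enolisable position (the other α-carbon is a cyclopropane CH) should give the enone and remove the undefined methyl stereocentre.

Step 4
Reactants: 7 (1S,5R)-4-methylbicyclo[3.1.0]hex-3-en-2-one; 8 vinylmagnesium bromide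
Product: 10 (1S,4S,5R)-4-ethenyl-4-methylbicyclo[3.1.0]hexan-2-one, via silyl enol ether 9 (not isolated)
Conditions: 8 (1.5 equiv), CuBr·SMe2 (10 mol %), Me3SiCl (2 equiv), THF, −78 °C; then 1 M HCl, 0 °C
Reagents that add atoms: vinylmagnesium bromide 8, C=C[Mg]Br; chlorotrimethylsilane, C[Si](C)(C)Cl (silyl group only in intermediate 9)
Why: Copper-catalysed, silyl chloride-accelerated conjugate addition of the vinyl Grignard reagent to the β-methyl enone; the reagent should enter the convex face anti to the cyclopropane CH2, which sets C10 with CH3 syn to CH2-2 as in the target.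

Step 5
Reactants: 10 (1S,4S,5R)-4-ethenyl-4-methylbicyclo[3.1.0]hexan-2-one; 11 methyl bromoacetate
Product: 12 methyl 2-(4-ethenyl-4-methyl-2-oxobicyclo[3.1.0]hexan-3-yl)acetate
Conditions: LiN(i-Pr)2 (1.1 equiv), THF, −78 °C; 11 (1.3 equiv), DMPU, −78 to −20 °C
Reagents that add atoms: methyl bromoacetate 11, COC(=O)CBr
Why: Kinetic ketone enolate alkylation (SN2): the ketone can enolise only toward C5, and the C5 configuration is of no consequence because it is epimerisable and later sp2.

Step 6
Reactants: 12 methyl 2-(4-ethenyl-4-methyl-2-oxobicyclo[3.1.0]hexan-3-yl)acetate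
Product: 13 methyl 2-(4-acetyl-4-methyl-2-oxobicyclo[3.1.0]hexan-3-yl)acetate
Conditions: PdCl2 (10 mol %), CuCl (1 equiv), O2 (1 atm), DMF/H2O 7:1, 20 °C
Reagents that add atoms: water, O (oxygen of the new ketone; O2 is the terminal oxidant)
Why: Tsuji–Wacker oxidation of the terminal vinyl group should give the methyl ketone by Markovnikov hydroxypalladation, leaving ketone and ester untouched.

Step 7
Reactants: 13 methyl 2-(4-acetyl-4-methyl-2-oxobicyclo[3.1.0]hexan-3-yl)acetate
Product: 14 tricyclic 4,7,9-triketone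
Conditions: KOt-Bu (2.2 equiv), THF, 0 to 20 °C; then 1 M HCl
Reagents that add atoms: none
Why: Intramolecular Claisen (Dieckmann-type) condensation of the methyl ketone enolate (C8) onto the ester (C7) closes ring B as a six-membered 1,3-diketone, the only ring-forming pathway that ends in a stabilised diketonate; C5 epimerises under the base so that the two side chains can meet.

Step 8
Reactants: 14 tricyclic 4,7,9-triketone
Product: 15 C4 enol triflate 7,9-dione
Conditions: KN(SiMe3)2 (2.2 equiv), THF, −78 °C; PhNTf2 (1.05 equiv), −78 to −30 °C; NH4Cl (aq)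
Reagents that add atoms: N-phenylbis(trifluoromethanesulfonimide), O=S(=O)(N(c1ccccc1)S(=O)(=O)C(F)(F)F)C(F)(F)F
Why: Enol triflate formation from a dianion: the first equivalent of base forms the unreactive 1,3-diketonate, the second the C4 ketone enolate at C5 (cyclopropyl C3–H is not enolisable), and only the more basic enolate oxygen should be triflated.

Step 9
Reactants: 15 C4 enol triflate 7,9-dione
Product: 16 C7 methyl vinylogous ester
Conditions: MeOH, TsOH·H2O (5 mol %), 3 Å molecular sieves, 20 °C
Reagents that add atoms: methanol, CO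
Why: Acid-catalysed vinylogous ester formation should occur at the less hindered C7 carbonyl and keep the C9 carbonyl next to the quaternary C10 (the regiochemistry known for 4,4-disubstituted cyclohexane-1,3-diones).

Step 10
Reactants: 16 C7 methyl vinylogous ester; 17 (tributylstannyl)methanol
Product: 18 C15 allylic alcohol
Conditions: 17 (1.5 equiv), Pd(PPh3)4 (5 mol %), LiCl (3 equiv), 1,4-dioxane, 95 °C
Reagents that add atoms: (tributylstannyl)methanol 17, CCCC[Sn](CCCC)(CCCC)CO
Why: Stille coupling of the enol triflate with the hydroxymethyl stannane installs C15 at C4, with the C4=C5 double bond fixed by the position of the triflate.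

Step 11
Reactants: 18 C15 allylic alcohol
Product: 19 C15 triethylsilyl ether
Conditions: Et3SiCl (1.2 equiv), imidazole, CH2Cl2, 0 °C
Reagents that add atoms: chlorotriethylsilane, CC[Si](Cl)(CC)CC
Why: Silyl ether protection of the primary allylic alcohol, chosen so that C15 can later be unmasked in the presence of secondary silyl ethers.

Step 12
Reactants: 19 C15 triethylsilyl ether
Product: 21 8α,9β-dihydroxy C7 ketone, via allylic alcohol 20 (not isolated)
Conditions: i-Bu2AlH (1.3 equiv), CH2Cl2, −78 °C; potassium sodium tartrate (aq); crude 20, dimethyldioxirane (1.1 equiv), acetone/CH2Cl2, −78 to −20 °C; then H2O, NaHCO3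
Reagents that add atoms: dimethyldioxirane, CC1(C)OO1; water, O
Why: 1,2-Reduction of the vinylogous ester carbonyl (Stork–Danheiser-type reduction) from the face opposite the quasi-axial CH3-14 should set the 9β-alcohol, and epoxidation of the electron-rich enol ether from the same open α face with hydrolytic opening (Rubottom-type oxidation) should give the C7 ketone and the 8α-alcohol; the acid-labile intermediate is not purified.

Step 13
Reactants: 21 8α,9β-dihydroxy C7 ketone
Product: 22 8α-triethylsilyl ether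
Conditions: Et3SiCl (1.1 equiv), imidazole, CH2Cl2, −20 to 0 °C
Reagents that add atoms: chlorotriethylsilane, CC[Si](Cl)(CC)CC
Why: Selective silylation (steric differentiation) of the α-keto C8 hydroxyl over the neopentyl C9 hydroxyl next to the quaternary C10.

Step 14
Reactants: 22 8α-triethylsilyl ether
Product: 23 9β-tert-butyldimethylsilyl ether
Conditions: t-BuMe2SiOTf (1.5 equiv), 2,6-lutidine, CH2Cl2, −40 to 0 °C
Reagents that add atoms: tert-butyldimethylsilyl trifluoromethanesulfonate, CC(C)(C)[Si](C)(C)OS(=O)(=O)C(F)(F)F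
Why: Silyl triflate silylation of the hindered C9 alcohol gives a group that survives the later fluoride cleavage of the C8 triethylsilyl ether.

Step 15
Reactants: 23 9β-tert-butyldimethylsilyl ether
Product: 24 dienyl triflate
Conditions: KN(SiMe3)2 (1.2 equiv), THF, −78 °C; PhNTf2 (1.3 equiv), −78 °C; NH4Cl (aq)
Reagents that add atoms: N-phenylbis(trifluoromethanesulfonimide), O=S(=O)(N(c1ccccc1)S(=O)(=O)C(F)(F)F)C(F)(F)F
Why: Enol triflate formation: deprotonation at C6 (α to the ketone and allylic to C4=C5) is favoured over the silyloxy-bearing C8–H and gives the C4=C5–C6=C7 diene; trapping at −78 °C should prevent loss of silanolate from C15.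

Step 16
Reactants: 11 methyl bromoacetate
Product: 25 (2-methoxy-2-oxoethyl)zinc bromide (Reformatsky reagent, titrated THF stock solution)
Conditions: Zn dust (1.5 equiv, activated with Me3SiCl, 5 mol %), THF, 40 °C; solution decanted from excess zinc, titrated with I2 and kept at 0 °C under argon
Reagents that add atoms: zinc, [Zn]
Why: Oxidative insertion of activated zinc into the C–Br bond (formation of the Reformatsky reagent) gives the zinc ester enolate as a THF solution that is made once and supplies both cross-couplings, steps 17 and 21.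

Step 17
Reactants: 24 dienyl triflate; 25 (2-methoxy-2-oxoethyl)zinc bromide
Product: 26 monomer ester
Conditions: 25 (2 equiv, THF solution from step 16), Pd(PPh3)4 (5 mol %), THF, 60 °C
Reagents that add atoms: (2-methoxy-2-oxoethyl)zinc bromide 25, COC(=O)C[Zn]Br
Why: Negishi-type cross-coupling of the Reformatsky zinc enolate with the alkenyl triflate (oxidative addition to zerovalent palladium, transmetalation from zinc, reductive elimination) installs the C11–C12 acetate arm at C7 without touching a stereocentre.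

Step 18
Reactants: 24 dienyl triflate
Product: 27 C15 alcohol triflate
Conditions: pyridinium p-toluenesulfonate (0.2 equiv), MeOH/CH2Cl2 1:4, −10 °C
Reagents that add atoms: none
Why: Acid-catalysed methanolysis (selective desilylation) cleaves the primary allylic triethylsilyl ether much faster than the hindered secondary silyl ethers.

Step 19
Reactants: 27 C15 alcohol triflate
Product: 28 C15 bromide triflate
Conditions: CBr4 (1.3 equiv), Ph3P (1.3 equiv), 2,6-lutidine, CH2Cl2, −20 °C
Reagents that add atoms: carbon tetrabromide, BrC(Br)(Br)Br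
Why: Appel bromination converts the primary allylic alcohol to the bromide under neutral conditions by SN2 at C15 (SN2′ would need attack at the fully substituted C5).

Step 20
Reactants: 26 monomer ester; 28 C15 bromide triflate
Product: 29 seco-dimer triflate
Conditions: 26 (1.1 equiv), LiN(SiMe3)2 (1.1 equiv), THF/DMPU 10:1, −78 °C; then 28, −78 to −40 °C; AcOH
Reagents that add atoms: none
Why: Lithium dienolate alkylation: 26 is deprotonated at C11 and reacts at its α-carbon with the allylic bromide by SN2 to form the first C11–C15′ bond; the electrophile has no enolisable arm and so cannot be deprotonated, and the new C11 centre forms as an epimer mixture that step 25 erases.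

Step 21
Reactants: 29 seco-dimer triflate; 25 (2-methoxy-2-oxoethyl)zinc bromide
Product: 30 seco-dimer diester
Conditions: 25 (2 equiv, THF solution from step 16), Pd(PPh3)4 (5 mol %), THF, 60 °C
Reagents that add atoms: (2-methoxy-2-oxoethyl)zinc bromide 25, COC(=O)C[Zn]Br
Why: The same Negishi-type coupling of the Reformatsky reagent with the remaining alkenyl triflate installs the second acetate arm; the weakly basic zinc enolate should leave the C11–H ester alone.

Step 22
Reactants: 30 seco-dimer diester
Product: 31 seco-dimer C15 alcohol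
Conditions: pyridinium p-toluenesulfonate (0.2 equiv), MeOH/CH2Cl2 1:4, −10 °C
Reagents that add atoms: none
Why: Selective acid-catalysed methanolysis of the single primary allylic triethylsilyl ether, as in step 18.

Step 23
Reactants: 31 seco-dimer C15 alcohol
Product: 32 seco-dimer C15 bromide
Conditions: CBr4 (1.3 equiv), Ph3P (1.3 equiv), 2,6-lutidine, CH2Cl2, −20 °C
Reagents that add atoms: carbon tetrabromide, BrC(Br)(Br)Br
Why: Appel bromination of the primary allylic alcohol, as in step 19; both esters and all silyl ethers are inert to it.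

Step 24
Reactants: 32 seco-dimer C15 bromide
Product: 33 macrocyclic diester (both C11–H, epimer mixture)
Conditions: LiN(SiMe3)2 (2.2 equiv), THF, 1 mM, slow addition of 32, −78 to −40 °C; AcOH at −78 °C
Reagents that add atoms: none
Why: Intramolecular ester enolate alkylation under high dilution closes the 12-membered ring by SN2 at the primary allylic C15; if the tertiary C11–H is removed instead, the trienolate loses bromide to a tetraene that the other enolate attacks at the same C15, so both pathways should end in 33 with no stereocentre to control.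

Step 25
Reactants: 33 macrocyclic diester; 34 iodomethane
Product: 35 macrocyclic diester with both C11 quaternary centres
Conditions: LiN(SiMe3)2 (3 equiv), THF/DMPU 10:1, −78 to −40 °C; then CH3I (10 equiv), −78 to −20 °C
Reagents that add atoms: iodomethane 34, CI
Why: LiN(SiMe3)2 removes both C11–H (each α to the ester and allylic to C6=C7), and the two lithium dienolates react at their α-carbons with CH3I by SN2 to form both C11–CH3 bonds. The closest known reaction type is the α-alkylation of alkenyl-substituted (β,γ-unsaturated) ester enolates to quaternary centres under cyclic, ring-conformation control. No ring is closed. Each new C11 centre is controlled by the conformation of the 12-membered ring: the C11–C15′ bond lies near the diene plane on the C6–H side, the α face of each enolate is turned into the fold of the macrocycle and flanked by the 8α-triethylsilyloxy group, and methyl is expected to enter the open β face (the face of CH3-14), which is the target configuration; both C11 epimers of 33 give the same planar enolates. The step needs α-C-alkylation over γ/ε-C- and O-alkylation, secured by the lithium dienolate and the small SN2 electrophile, and the same face at both symmetry-related centres, secured by the twofold symmetry of the substrate; no carbonyl is present at C8, so C9 is not enolised.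

Step 26
Reactants: 35 macrocyclic diester with both C11 quaternary centres
Product: 37 bis(dienone) bis(9-O-silyl ether), via diol 36 (not isolated)
Conditions: HF·pyridine, pyridine, THF, 0 °C; NaHCO3 (aq); crude 36, MnO2 (20 equiv), CH2Cl2, 20 °C
Reagents that add atoms: none
Why: Fluoride cleavage of the two C8 triethylsilyl ethers (the more hindered C9 tert-butyldimethylsilyl ethers should stay) and immediate MnO2 oxidation of the allylic alcohols gives the two dienones; telescoping keeps the free C8 hydroxyl, which sits next to the C12 ester, from lactonising.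

Step 27
Reactants: 37 bis(dienone) bis(9-O-silyl ether)
Product: 38 cycloshizukaol A
Conditions: HF (48 % aq), MeCN, 0 to 20 °C
Reagents that add atoms: none
Why: Acidic fluoride desilylation of the two α-silyloxy ketones releases the C9 hydroxyls without base, so the enolisable C9 centres and the α-ketols should not epimerise or rearrange.

## Compound list

1 | (S)-epichlorohydrin, (2S)-2-(chloromethyl)oxirane | ClC[C@@H]1CO1 | starting material
2 | crotylmagnesium chloride (but-2-en-1-ylmagnesium chloride, THF solution) | CC=CC[Mg]Cl | starting material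
3 | (2S)-1-chloro-4-methylhex-5-en-2-ol, both C4 epimers | ClC[C@@H](O)CC(C)C=C | intermediate
4 | (2S)-2-(2-methylbut-3-en-1-yl)oxirane, both side-chain epimers | C=CC(C)C[C@H]1CO1 | intermediate
5 | 4-methylbicyclo[3.1.0]hexan-2-ol, (2S)-carbinol with OH trans to the cyclopropane CH2, ring-fusion carbons as in 7, both C4 epimers | O[C@H]1CC(C)[C@@H]2C[C@H]12 | intermediate
6 | 4-methylbicyclo[3.1.0]hexan-2-one, ring-fusion carbons as in 7, both C4 epimers | O=C1CC(C)[C@@H]2C[C@H]12 | intermediate
7 | (1S,5R)-4-methylbicyclo[3.1.0]hex-3-en-2-one | O=C1C=C(C)[C@@H]2C[C@H]12 | intermediate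
8 | vinylmagnesium bromide (THF solution) | C=C[Mg]Br | starting material
9 | trimethylsilyl enol ether of 10 | C[Si](C)(C)OC1=C[C@@](C)(C=C)[C@@H]2C[C@H]12 | intermediate
10 | (1S,4S,5R)-4-ethenyl-4-methylbicyclo[3.1.0]hexan-2-one, vinyl anti and methyl syn to the cyclopropane CH2 | O=C1C[C@@](C)(C=C)[C@@H]2C[C@H]12 | intermediate
11 | methyl bromoacetate | COC(=O)CBr | starting material
12 | methyl 2-(4-ethenyl-4-methyl-2-oxobicyclo[3.1.0]hexan-3-yl)acetate, ring carbons as in 10, both epimers at the acetate-bearing carbon (C5) | O=C1C(CC(=O)OC)[C@@](C)(C=C)[C@@H]2C[C@H]12 | intermediate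
13 | methyl 2-(4-acetyl-4-methyl-2-oxobicyclo[3.1.0]hexan-3-yl)acetate, ring carbons as in 10, both C5 epimers | O=C1C(CC(=O)OC)[C@@](C)(C(C)=O)[C@@H]2C[C@H]12 | intermediate
14 | tricyclic triketone (lindenane numbering): cyclopropane C1–C2–C3 with CH2-2 syn to CH3-14, ketones at C4, C7 and C9, C5–H either epimer | O=C1C2CC(=O)CC(=O)[C@@]2(C)[C@@H]2C[C@H]12 | intermediate
15 | C4 enol triflate of 14: C4(OTf)=C5, ring B 7,9-dione | FC(F)(F)S(=O)(=O)OC1=C2CC(=O)CC(=O)[C@@]2(C)[C@@H]2C[C@H]12 | intermediate
16 | vinylogous ester: C4(OTf)=C5, C7(OCH3)=C8, C9 ketone | FC(F)(F)S(=O)(=O)OC1=C2CC(OC)=CC(=O)[C@@]2(C)[C@@H]2C[C@H]12 | intermediate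
17 | (tributylstannyl)methanol | CCCC[Sn](CCCC)(CCCC)CO | starting material
18 | allylic alcohol: C15–OH on C4=C5, C7(OCH3)=C8, C9 ketone | OCC1=C2CC(OC)=CC(=O)[C@@]2(C)[C@@H]2C[C@H]12 | intermediate
19 | C15 triethylsilyl ether of 18 | CC[Si](CC)(CC)OCC1=C2CC(OC)=CC(=O)[C@@]2(C)[C@@H]2C[C@H]12 | intermediate
20 | 9β-alcohol: C15–OSiEt3, C4=C5, C7(OCH3)=C8 | CC[Si](CC)(CC)OCC1=C2CC(OC)=C[C@H](O)[C@@]2(C)[C@@H]2C[C@H]12 | intermediate
21 | 8α,9β-dihydroxy C7 ketone: C15–OSiEt3, C4=C5 | CC[Si](CC)(CC)OCC1=C2CC(=O)[C@@H](O)[C@H](O)[C@@]2(C)[C@@H]2C[C@H]12 | intermediate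
22 | 8α-triethylsilyl ether of 21, 9β-OH free | CC[Si](CC)(CC)OCC1=C2CC(=O)[C@@H](O[Si](CC)(CC)CC)[C@H](O)[C@@]2(C)[C@@H]2C[C@H]12 | intermediate
23 | C7 ketone with 8α-OSiEt3 and 9β-OSiMe2t-Bu, C15–OSiEt3 | CC[Si](CC)(CC)OCC1=C2CC(=O)[C@@H](O[Si](CC)(CC)CC)[C@H](O[Si](C)(C)C(C)(C)C)[C@@]2(C)[C@@H]2C[C@H]12 | intermediate
24 | dienyl triflate: C15–OSiEt3, C4=C5–C6=C7(OTf), 8α-OSiEt3, 9β-OSiMe2t-Bu | CC[Si](CC)(CC)OCC1=C2C=C(OS(=O)(=O)C(F)(F)F)[C@@H](O[Si](CC)(CC)CC)[C@H](O[Si](C)(C)C(C)(C)C)[C@@]2(C)[C@@H]2C[C@H]12 | intermediate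
25 | (2-methoxy-2-oxoethyl)zinc bromide (Reformatsky reagent, THF stock solution) | COC(=O)C[Zn]Br | intermediate
26 | monomer ester: as 24 with CH2CO2CH3 (C11, C12) on C7 in place of the triflate | CC[Si](CC)(CC)OCC1=C2C=C(CC(=O)OC)[C@@H](O[Si](CC)(CC)CC)[C@H](O[Si](C)(C)C(C)(C)C)[C@@]2(C)[C@@H]2C[C@H]12 | intermediate
27 | C15 alcohol of 24 (C7 triflate kept) | OCC1=C2C=C(OS(=O)(=O)C(F)(F)F)[C@@H](O[Si](CC)(CC)CC)[C@H](O[Si](C)(C)C(C)(C)C)[C@@]2(C)[C@@H]2C[C@H]12 | intermediate
28 | C15 bromide of 24 (C7 triflate kept) | BrCC1=C2C=C(OS(=O)(=O)C(F)(F)F)[C@@H](O[Si](CC)(CC)CC)[C@H](O[Si](C)(C)C(C)(C)C)[C@@]2(C)[C@@H]2C[C@H]12 | intermediate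
29 | seco-dimer triflate: C11 of the ester half bonded to C15′ of the triflate half; ester half keeps C15–OSiEt3, other half keeps C7′–OTf; C11 epimers | CC[Si](CC)(CC)OCC1=C2C=C(C(C(=O)OC)CC3=C4C=C(OS(=O)(=O)C(F)(F)F)[C@@H](O[Si](CC)(CC)CC)[C@H](O[Si](C)(C)C(C)(C)C)[C@@]4(C)[C@@H]4C[C@H]34)[C@@H](O[Si](CC)(CC)CC)[C@H](O[Si](C)(C)C(C)(C)C)[C@@]2(C)[C@@H]2C[C@H]12 | intermediate
30 | seco-dimer diester: as 29 with CH2CO2CH3 on C7′ in place of the triflate | CC[Si](CC)(CC)OCC1=C2C=C(C(C(=O)OC)CC3=C4C=C(CC(=O)OC)[C@@H](O[Si](CC)(CC)CC)[C@H](O[Si](C)(C)C(C)(C)C)[C@@]4(C)[C@@H]4C[C@H]34)[C@@H](O[Si](CC)(CC)CC)[C@H](O[Si](C)(C)C(C)(C)C)[C@@]2(C)[C@@H]2C[C@H]12 | intermediate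
31 | seco-dimer C15 alcohol (from 30) | OCC1=C2C=C(C(C(=O)OC)CC3=C4C=C(CC(=O)OC)[C@@H](O[Si](CC)(CC)CC)[C@H](O[Si](C)(C)C(C)(C)C)[C@@]4(C)[C@@H]4C[C@H]34)[C@@H](O[Si](CC)(CC)CC)[C@H](O[Si](C)(C)C(C)(C)C)[C@@]2(C)[C@@H]2C[C@H]12 | intermediate
32 | seco-dimer C15 bromide (from 31) | BrCC1=C2C=C(C(C(=O)OC)CC3=C4C=C(CC(=O)OC)[C@@H](O[Si](CC)(CC)CC)[C@H](O[Si](C)(C)C(C)(C)C)[C@@]4(C)[C@@H]4C[C@H]34)[C@@H](O[Si](CC)(CC)CC)[C@H](O[Si](C)(C)C(C)(C)C)[C@@]2(C)[C@@H]2C[C@H]12 | intermediate
33 | macrocyclic dimethyl ester lacking both C11 methyls, 8α-OSiEt3 and 9β-OSiMe2t-Bu on each half, C11 epimer mixture | COC(=O)C1CC2=C3C=C([C@@H](O[Si](CC)(CC)CC)[C@H](O[Si](C)(C)C(C)(C)C)[C@@]3(C)[C@@H]3C[C@H]23)C(C(=O)OC)CC2=C3C=C1[C@@H](O[Si](CC)(CC)CC)[C@H](O[Si](C)(C)C(C)(C)C)[C@@]3(C)[C@@H]1C[C@H]21 | intermediate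
34 | iodomethane | CI | starting material
35 | macrocyclic dimethyl ester with both C11 quaternary centres, silyl ethers as in 33 | COC(=O)[C@]1(C)CC2=C3C=C([C@@H](O[Si](CC)(CC)CC)[C@H](O[Si](C)(C)C(C)(C)C)[C@@]3(C)[C@@H]3C[C@H]23)[C@](C)(C(=O)OC)CC2=C3C=C1[C@@H](O[Si](CC)(CC)CC)[C@H](O[Si](C)(C)C(C)(C)C)[C@@]3(C)[C@@H]1C[C@H]21 | intermediate
36 | 8α,8′α-diol of 35 (9-O-silyl ethers kept) | COC(=O)[C@]1(C)CC2=C3C=C([C@@H](O)[C@H](O[Si](C)(C)C(C)(C)C)[C@@]3(C)[C@@H]3C[C@H]23)[C@](C)(C(=O)OC)CC2=C3C=C1[C@@H](O)[C@H](O[Si](C)(C)C(C)(C)C)[C@@]3(C)[C@@H]1C[C@H]21 | intermediate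
37 | bis(dienone): C8 and C8′ ketones, 9β-OSiMe2t-Bu on each half | COC(=O)[C@]1(C)CC2=C3C=C(C(=O)[C@H](O[Si](C)(C)C(C)(C)C)[C@@]3(C)[C@@H]3C[C@H]23)[C@](C)(C(=O)OC)CC2=C3C=C1C(=O)[C@H](O[Si](C)(C)C(C)(C)C)[C@@]3(C)[C@@H]1C[C@H]21 | intermediate
38 | cycloshizukaol A | COC(=O)[C@]1(C)CC2=C3C=C(C(=O)[C@H](O)[C@@]3(C)[C@@H]3C[C@H]23)[C@](C)(C(=O)OC)CC2=C3C=C1C(=O)[C@H](O)[C@@]3(C)[C@@H]1C[C@H]21 | target

## Step count and risks

Total step count: 27. Longest linear sequence: 25 steps (steps 1–15 and 18–27). Step 16 (zinc reagent 25 from 11) and step 17 (24 to 26) lie off this line.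

**Steps most likely to fail**

1. Step 25. Methyl may enter the α face of one or both dienolates (poor or reversed facial selectivity), which gives C11 epimers that cannot be corrected afterwards. The fallback reverses the order in which CH3 and CH2-15′ are attached to C11, so that the same facial preference of the C11 enolate delivers the opposite configuration.
   - It sets out from dienyl triflate 24, which is coupled (Pd(PPh3)4, THF) with the zinc reagent of methyl 2-bromopropanoate (made in the flask from the bromide and zinc dust) to give the α-methyl monomer ester F1.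
   - The lithium enolate of F1 is alkylated with bromide 28 to give the seco-dimer triflate F2, whose quaternary C11 is made with the allylic bromide as electrophile.
   - A second coupling with the propanoate zinc reagent gives the diester F3, methanolysis of the primary silyl ether gives the alcohol F4, and Appel bromination gives the bromide F5.
   - Ring-closing alkylation of F5 (LiN(SiMe3)2, high dilution) forms the second quaternary centre, and the sequence comes back to the route at 35.

2. Step 24. Intermolecular alkylation and oligomer formation may outrun the slow closure of the 12-membered ring. The fallback closes the ring at the C7′–C11′ bond instead.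
   - It sets out from seco-dimer triflate 29: methanolysis gives the C15 alcohol F6 and Appel bromination the C15 bromide F7.
   - Alkylation of the lithium enolate of methyl acetate (excess, −78 °C) with F7 gives the homologated ester triflate F8, which carries the future C11′ as a CH2 on C15.
   - Intramolecular palladium-catalysed α-alkenylation of the ester enolate with the dienyl triflate (LiN(SiMe3)2, 2.2 equiv, Pd(dba)2/P(t-Bu)3, toluene, high dilution; the less stabilised CH2 enolate couples) comes back to the route at 33.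

3. Step 10. Oxidative addition and transmetalation at the hindered tetrasubstituted enol triflate may be slow, with reduction of the triflate or decomposition of the stannane taking over. The fallback brings C15 in as a carboxyl carbon.
   - It sets out from 16: methoxycarbonylation (Pd(OAc)2/dppp, CO 1 atm, MeOH, Et3N, DMF, 70 °C) gives the C15 methyl ester F9.
   - i-Bu2AlH (excess, −78 °C) reduces the ester and the C9 carbonyl together to the diol F10 (C15–OH and 9β-OH).
   - Selective silylation of the primary alcohol (Et3SiCl, imidazole, −40 °C) comes back to the route at 20, which is then oxidised as in step 12.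

## Further compounds

F1 | step 25 | α-methyl monomer ester: as 26 with CH(CH3)CO2CH3 on C7, C11 epimers | CC[Si](CC)(CC)OCC1=C2C=C(C(C)C(=O)OC)[C@@H](O[Si](CC)(CC)CC)[C@H](O[Si](C)(C)C(C)(C)C)[C@@]2(C)[C@@H]2C[C@H]12
F2 | step 25 | seco-dimer triflate with quaternary C11 (CH3, CO2CH3, C7, C15′), C7′–OTf, C15–OSiEt3 | CC[Si](CC)(CC)OCC1=C2C=C([C@](C)(C(=O)OC)CC3=C4C=C(OS(=O)(=O)C(F)(F)F)[C@@H](O[Si](CC)(CC)CC)[C@H](O[Si](C)(C)C(C)(C)C)[C@@]4(C)[C@@H]4C[C@H]34)[C@@H](O[Si](CC)(CC)CC)[C@H](O[Si](C)(C)C(C)(C)C)[C@@]2(C)[C@@H]2C[C@H]12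
F3 | step 25 | seco-dimer diester: as F2 with CH(CH3)CO2CH3 on C7′ | CC[Si](CC)(CC)OCC1=C2C=C([C@](C)(C(=O)OC)CC3=C4C=C(C(C)C(=O)OC)[C@@H](O[Si](CC)(CC)CC)[C@H](O[Si](C)(C)C(C)(C)C)[C@@]4(C)[C@@H]4C[C@H]34)[C@@H](O[Si](CC)(CC)CC)[C@H](O[Si](C)(C)C(C)(C)C)[C@@]2(C)[C@@H]2C[C@H]12
F4 | step 25 | C15 alcohol of F3 | OCC1=C2C=C([C@](C)(C(=O)OC)CC3=C4C=C(C(C)C(=O)OC)[C@@H](O[Si](CC)(CC)CC)[C@H](O[Si](C)(C)C(C)(C)C)[C@@]4(C)[C@@H]4C[C@H]34)[C@@H](O[Si](CC)(CC)CC)[C@H](O[Si](C)(C)C(C)(C)C)[C@@]2(C)[C@@H]2C[C@H]12
F5 | step 25 | C15 bromide of F3 | BrCC1=C2C=C([C@](C)(C(=O)OC)CC3=C4C=C(C(C)C(=O)OC)[C@@H](O[Si](CC)(CC)CC)[C@H](O[Si](C)(C)C(C)(C)C)[C@@]4(C)[C@@H]4C[C@H]34)[C@@H](O[Si](CC)(CC)CC)[C@H](O[Si](C)(C)C(C)(C)C)[C@@]2(C)[C@@H]2C[C@H]12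
F6 | step 24 | C15 alcohol of seco-dimer triflate 29 | OCC1=C2C=C(C(C(=O)OC)CC3=C4C=C(OS(=O)(=O)C(F)(F)F)[C@@H](O[Si](CC)(CC)CC)[C@H](O[Si](C)(C)C(C)(C)C)[C@@]4(C)[C@@H]4C[C@H]34)[C@@H](O[Si](CC)(CC)CC)[C@H](O[Si](C)(C)C(C)(C)C)[C@@]2(C)[C@@H]2C[C@H]12
F7 | step 24 | C15 bromide of seco-dimer triflate 29 | BrCC1=C2C=C(C(C(=O)OC)CC3=C4C=C(OS(=O)(=O)C(F)(F)F)[C@@H](O[Si](CC)(CC)CC)[C@H](O[Si](C)(C)C(C)(C)C)[C@@]4(C)[C@@H]4C[C@H]34)[C@@H](O[Si](CC)(CC)CC)[C@H](O[Si](C)(C)C(C)(C)C)[C@@]2(C)[C@@H]2C[C@H]12
F8 | step 24 | homologated ester triflate: C15 bears CH2CO2CH3 (future C11′), C7′–OTf kept | COC(=O)CCC1=C2C=C(C(C(=O)OC)CC3=C4C=C(OS(=O)(=O)C(F)(F)F)[C@@H](O[Si](CC)(CC)CC)[C@H](O[Si](C)(C)C(C)(C)C)[C@@]4(C)[C@@H]4C[C@H]34)[C@@H](O[Si](CC)(CC)CC)[C@H](O[Si](C)(C)C(C)(C)C)[C@@]2(C)[C@@H]2C[C@H]12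
F9 | step 10 | C15 methyl ester on C4=C5, C7(OCH3)=C8, C9 ketone | COC(=O)C1=C2CC(OC)=CC(=O)[C@@]2(C)[C@@H]2C[C@H]12
F10 | step 10 | diol: C15–OH and 9β-OH, C4=C5, C7(OCH3)=C8 | OCC1=C2CC(OC)=C[C@H](O)[C@@]2(C)[C@@H]2C[C@H]12
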